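**Time first.** Time is the first thing to watch on repeating this run. The ochre flask is asked about at 20 min, and I follow one mole of solid substrate, the limiting reagent, through its forks until the books close.

| flask | solid substrate | remark | time |
|---|---|---|---|
| ochre | 0.49 M | the very flask that is asked about, followed so far |  |
| amber | 0.98 M | run made earlier |  |
| flask | 0.49 M |  | 20 min |

ochre run (percent of the solid substrate charged)

| time / s | solid substrate / % | target / % | isomer of the product / % |
|---|---|---|---|
| 10.0 | 94.5 | 0.6 | 0.1 |
| 20.0 | 90.4 | 2.4 | 0.7 |
| 40.0 | 82.0 | 3.7 | 4.1 |
| 90.0 | 63.7 | 11.6 | 10.5 |

amber run (percent of the solid substrate charged)

| time / min | solid substrate / % | target / % | isomer of the product / % |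
|---|---|---|---|
| 2.50 | 70.7 | 10.2 | 9.9 |
| 8.00 | 13.4 | 33.7 | 36.3 |
| 12.0 | 0 | 41.6 | 45.1 |
| 20.0 | 0.1 | 40.9 | 45.2 |

(standard deviation of a reading: 0.5 percentage points)

- why nothing more happens at 20 min, or that something still does (for what has run out or reacted, a solid counts together with what of it has only dissolved; other conformer counts as not reacted) (all of the solid substrate has reacted / it is still moving / forward and back rates have come level)
- part of the solid substrate that has turned into other species by 20 min (what has only dissolved and other conformer do not count)
- target at 20 min, in percent of the solid substrate charged
- isomer of the product at 20 min, in percent of the solid substrate charged
- third product at 20 min, in percent of the solid substrate charged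

- solid substrate is a solid; its amount is given per volume of the solution
- the earlier runs were read with a standard deviation of 0.5 percentage points
- at the start none of the solid substrate is in solution
- in a conversion other conformer counts as not yet reacted; third conformer counts as reacted
- what has only dissolved of solid substrate counts as not reacted
- the reaction counts as stopped when no species that holds the solid substrate changes by six tenths of a point or more over the second half of the time

**The solid entry.** The ochre flask has lost 36.3 % of its charge by 90.0 s. At that pace its solid lasts about 4.13 min, which is earlier than the asked time. On average the ochre flask loses 1.98 mM/s up to its last reading and the amber run 1.91 mM/s up to its first, about the same, although the amber run holds twice the charge. I therefore expect both solutions to be fed alike and to divide alike.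

**The product entries.** Between 12.0 min and 20.0 min the amber readings of the two products move by at most 0.7 percentage points, against a scatter of 0.5 points in each reading, so I average the two. Target reads 41.2 %: this is the target share, the part of each mole charged that ends as target. Isomer of the product reads 45.1 %. The unread remainder, 13.6 %, I book as third product, and the books close. I carry these shares to the ochre flask.

**The forecast.** It says all of the solid substrate has reacted, with conversion 100 %, target 41.3 %, isomer of the product 45.2 % and third product 13.5 %. Its ground: “Selectivity appears roughly concentration-independent”.

**The result.** The ochre flask gives all of the solid substrate has reacted, with conversion 100 %, target 41.5 %, isomer of the product 45.2 % and third product 13.2 %.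

    starting material ⇌ other conformer (K = 1.10, k = 0.0775 /s)
    starting material → target (k = 0.0331 /s)
    other conformer → isomer of the product (k = 0.0823 /s)
    other conformer ⇌ third conformer (K = 1.15, k = 0.101 /s)
    third conformer → third product (k = 0.0275 /s)
    solid substrate ⇌ starting material, rate k6*(cs6 - [starting material]) while solid is left; crystals form when [starting material] > cs6 (solubility = 36.0 mM, k = 0.115 /s)
    starting material ⇌ dormant form (K = 0.980, k = 0.0265 /s)

**The main fork.** The target share of 41.2 %, read in the amber run, meets 41.5 % in the ochre flask. With the loss of starting material to other conformer struck out, both ways, target goes from 41.5 % to >99.9 %, so this fork is the main reason for the shortfall.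

**Second flask.** For a neighbour charged with 1.2 M I reckon, at the ochre pace, that the solid lasts about 10.1 min, earlier than 20 min, so the target share promises 41.2 % of its charge, or 0.494 M target. Computed, that neighbour gives 41.5 % of its charge, with 0 % of the solid substrate left.

All runs were generated by integration for an exercise, and the scatter is random.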